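## Retrosynthetic overview

1. The C6–OH comes from C6–Br of bromochromene 14 (Br/Li exchange, borate, oxidation) as the last step.
2. The pyran ring is the only ring made (the benzene ring is bought). It is closed at C3=C4 by ring-closing metathesis of styrenyl allyl ether 13, i.e. a Ru-carbene [2+2] cycloaddition/cycloreversion that leaves C2 untouched. A closure at O1–C2 through an o-quinone methide (oxa-6π) would pass through a planar C2 and give racemate, so it is not used.
3. The aryl–O bond comes from SNAr of the tertiary alkoxide of (S)-geranyllinalool 9 on 5-bromo-2-fluoro-3-methylbenzaldehyde 10, then CHO → CH=CH2. The C–O bond at the stereocentre is never broken.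
4. Alcohol 9 comes from (S)-linalool 1, which carries the only stereocentre, and geranyl phenyl sulfone 6, joined at C8 by allylic oxidation, chlorination, sulfone alkylation and desulfonylation.

Assumption: the target is (2S), which maps onto C3 of (S)-(+)-linalool; 1 (≥95 % ee lot) and 10 are taken as catalogue items, the product ee equals that of 1, and chromenes 14–17 are kept from light, acid and heat.

## Route

Step 1
Reactants: 1 (S)-(+)-linalool
Product: 2 (2E,6S)-2,6-dimethylocta-2,7-diene-1,6-diol
Conditions: SeO2 (0.3 eq), t-BuOOH (3 eq), salicylic acid (0.1 eq), CH2Cl2, rt, 24 h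
Reagents that add atoms: tert-butyl hydroperoxide CC(C)(C)OO (net oxygen donor, relayed by catalytic selenium dioxide O=[Se]=O)
Why: Riley/Sharpless allylic oxidation (ene reaction, then [2,3]-sigmatropic shift of the allylseleninic acid) hydroxylates only the (E)-methyl of the trisubstituted olefin, since the vinyl group has no allylic C–H and the carbinol stereocentre is not involved.

Step 2
Reactants: 2 (2E,6S)-2,6-dimethylocta-2,7-diene-1,6-diol
Product: 4 (3S,6E)-8-chloro-3,7-dimethylocta-1,6-dien-3-ol, via alkoxydimethylsulfonium chloride 3 (not isolated)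
Conditions: NCS (1.1 eq), Me2S (1.2 eq), CH2Cl2, 0 → −20 °C; then 2, −20 → 0 °C
Reagents that add atoms: N-chlorosuccinimide O=C1CCC(=O)N1Cl
Why: Corey–Kim chlorination, in which only the primary allylic alcohol forms the alkoxysulfonium salt and is displaced by chloride (SN2, no allylic shift) while the hindered tertiary alcohol stays free.

Step 3
Reactants: 5 geranyl bromide
Product: 6 geranyl phenyl sulfone
Conditions: PhSO2Na (1.2 eq), DMF, rt, 12 h
Reagents that add atoms: sodium benzenesulfinate [Na+].[O-]S(=O)c1ccccc1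
Why: SN2 S-alkylation of the sulfinate by the primary allylic bromide gives the sulfone with the E-olefin unchanged.

Step 4
Reactants: 6 geranyl phenyl sulfone; 4 (3S,6E)-8-chloro-3,7-dimethylocta-1,6-dien-3-ol
Product: 8 (3S,6E,10E)-3,7,11,15-tetramethyl-9-(phenylsulfonyl)hexadeca-1,6,10,14-tetraen-3-ol (C9 epimers), via lithiated geranyl phenyl sulfone 7 (not isolated)
Conditions: 6 (2.2 eq), n-BuLi (2.1 eq), THF/DMPU, −78 °C; then 4 (1 eq), −78 → −20 °C
Reagents that add atoms: none
Why: Biellmann-type sulfone alkylation, in which the α-sulfonyl allyl anion attacks the primary allylic chloride at its α-carbon (SN2) and joins the units head-to-tail with both E-olefins intact; the extra equivalent of anion covers the free OH, and the uncontrolled C9 centre is removed in step 5.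

Step 5
Reactants: 8 (3S,6E,10E)-3,7,11,15-tetramethyl-9-(phenylsulfonyl)hexadeca-1,6,10,14-tetraen-3-ol
Product: 9 (3S,6E,10E)-3,7,11,15-tetramethylhexadeca-1,6,10,14-tetraen-3-ol [(S)-geranyllinalool]
Conditions: PdCl2(dppp) (5 mol%), LiBHEt3 (3.5 eq), THF, 0 °C
Reagents that add atoms: none
Why: Pd(0)-catalysed reductive desulfonylation, where ionisation to the π-allyl-Pd and hydride delivery to the less substituted terminus replace SO2Ph by H without moving or isomerising the E-olefin; the tertiary carbinol is not ionised.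

Step 6
Reactants: 9 (S)-geranyllinalool; 10 5-bromo-2-fluoro-3-methylbenzaldehyde
Product: 12 5-bromo-3-methyl-2-{[(3S,6E,10E)-3,7,11,15-tetramethylhexadeca-1,6,10,14-tetraen-3-yl]oxy}benzaldehyde, via potassium alkoxide of geranyllinalool 11 (not isolated)
Conditions: KH (1.1 eq), THF, 0 °C → rt; then 10 (1.3 eq), DMF, 0 °C → rt
Reagents that add atoms: none
Why: SNAr (addition–elimination) of the tertiary alkoxide on the fluoride activated by the ortho-formyl group forms the aryl–O bond, and because the C–O bond at the stereocentre is never broken the (S) configuration is retained.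

Step 7
Reactants: 12 5-bromo-3-methyl-2-{[(3S,6E,10E)-3,7,11,15-tetramethylhexadeca-1,6,10,14-tetraen-3-yl]oxy}benzaldehyde
Product: 13 5-bromo-1-ethenyl-3-methyl-2-{[(3S,6E,10E)-3,7,11,15-tetramethylhexadeca-1,6,10,14-tetraen-3-yl]oxy}benzene
Conditions: Ph3PCH3Br (1.5 eq), KOtBu (1.4 eq), THF, 0 °C → rt
Reagents that add atoms: methyltriphenylphosphonium bromide C[P+](c1ccccc1)(c1ccccc1)c1ccccc1.[Br-]
Why: Wittig methylenation of the non-enolisable aryl aldehyde under basic, acid-free conditions gives the styrene without disturbing the tertiary allyl aryl ether or the aryl bromide.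

Step 8
Reactants: 13 5-bromo-1-ethenyl-3-methyl-2-{[(3S,6E,10E)-3,7,11,15-tetramethylhexadeca-1,6,10,14-tetraen-3-yl]oxy}benzene
Product: 14 (2S)-6-bromo-2,8-dimethyl-2-[(3E,7E)-4,8,12-trimethyltrideca-3,7,11-trien-1-yl]-2H-chromene
Conditions: Grubbs I, (PCy3)2Cl2Ru=CHPh (5 mol%), CH2Cl2 (0.01 M), rt → 40 °C, dark
Reagents that add atoms: none
Why: Ring-closing olefin metathesis (Ru-alkylidene [2+2] cycloaddition to a ruthenacyclobutane, then [2+2] cycloreversion) joins the two monosubstituted olefins into the 2H-pyran ring with loss of ethylene, the first-generation catalyst leaving the trisubstituted chain olefins alone and the quaternary stereocentre being a spectator.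

Step 9
Reactants: 14 (2S)-6-bromo-2,8-dimethyl-2-[(3E,7E)-4,8,12-trimethyltrideca-3,7,11-trien-1-yl]-2H-chromene
Product: 17 (2S)-2,8-dimethyl-2-[(3E,7E)-4,8,12-trimethyltrideca-3,7,11-trien-1-yl]-2H-chromen-6-ol (target), via aryllithium 15 (not isolated), via lithium aryltrimethoxyborate 16 (not isolated)
Conditions: n-BuLi (1.05 eq), THF, −78 °C; B(OMe)3 (2 eq), −78 → 0 °C; 30 % H2O2, aq NaOH, 0 °C; pH 7 work-up, dark
Reagents that add atoms: hydrogen peroxide OO
Why: Br–Li exchange, borate formation and alkaline peroxide oxidation (1,2-aryl shift from B to O) turn Ar–Br into Ar–OH at −78 to 0 °C, where the chromene neither ring-opens nor racemises and isolated olefins are inert.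

## Compound list

1 | (S)-(+)-linalool | C=C[C@@](C)(O)CCC=C(C)C | starting material
2 | (2E,6S)-2,6-dimethylocta-2,7-diene-1,6-diol | C=C[C@@](C)(O)CC/C=C(\C)CO | intermediate
3 | {[(2E,6S)-6-hydroxy-2,6-dimethylocta-2,7-dien-1-yl]oxy}dimethylsulfonium chloride | C=C[C@@](C)(O)CC/C=C(\C)CO[S+](C)C.[Cl-] | intermediate (not isolated)
4 | (3S,6E)-8-chloro-3,7-dimethylocta-1,6-dien-3-ol | C=C[C@@](C)(O)CC/C=C(\C)CCl | intermediate
5 | geranyl bromide, (2E)-1-bromo-3,7-dimethylocta-2,6-diene | CC(C)=CCC/C(C)=C/CBr | starting material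
6 | geranyl phenyl sulfone | CC(C)=CCC/C(C)=C/CS(=O)(=O)c1ccccc1 | intermediate
7 | α-lithio geranyl phenyl sulfone | [Li]C(/C=C(\C)CCC=C(C)C)S(=O)(=O)c1ccccc1 | intermediate (not isolated)
8 | (3S,6E,10E)-3,7,11,15-tetramethyl-9-(phenylsulfonyl)hexadeca-1,6,10,14-tetraen-3-ol, C9 epimers | C=C[C@@](C)(O)CC/C=C(\C)CC(/C=C(\C)CCC=C(C)C)S(=O)(=O)c1ccccc1 | intermediate
9 | (3S,6E,10E)-3,7,11,15-tetramethylhexadeca-1,6,10,14-tetraen-3-ol, (S)-geranyllinalool | C=C[C@@](C)(O)CC/C=C(\C)CC/C=C(\C)CCC=C(C)C | intermediate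
10 | 5-bromo-2-fluoro-3-methylbenzaldehyde | O=Cc1cc(Br)cc(C)c1F | starting material
11 | potassium (3S,6E,10E)-3,7,11,15-tetramethylhexadeca-1,6,10,14-tetraen-3-olate | C=C[C@@](C)([O-])CC/C=C(\C)CC/C=C(\C)CCC=C(C)C.[K+] | intermediate (not isolated)
12 | 5-bromo-3-methyl-2-{[(3S,6E,10E)-3,7,11,15-tetramethylhexadeca-1,6,10,14-tetraen-3-yl]oxy}benzaldehyde | C=C[C@@](C)(Oc1c(C)cc(Br)cc1C=O)CC/C=C(\C)CC/C=C(\C)CCC=C(C)C | intermediate
13 | 5-bromo-1-ethenyl-3-methyl-2-{[(3S,6E,10E)-3,7,11,15-tetramethylhexadeca-1,6,10,14-tetraen-3-yl]oxy}benzene | C=C[C@@](C)(Oc1c(C)cc(Br)cc1C=C)CC/C=C(\C)CC/C=C(\C)CCC=C(C)C | intermediate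
14 | (2S)-6-bromo-2,8-dimethyl-2-[(3E,7E)-4,8,12-trimethyltrideca-3,7,11-trien-1-yl]-2H-chromene | CC(C)=CCC/C(C)=C/CC/C(C)=C/CC[C@@]1(C)C=Cc2cc(Br)cc(C)c2O1 | intermediate
15 | {(2S)-2,8-dimethyl-2-[(3E,7E)-4,8,12-trimethyltrideca-3,7,11-trien-1-yl]-2H-chromen-6-yl}lithium | CC(C)=CCC/C(C)=C/CC/C(C)=C/CC[C@@]1(C)C=Cc2cc([Li])cc(C)c2O1 | intermediate (not isolated)
16 | lithium trimethoxy{(2S)-2,8-dimethyl-2-[(3E,7E)-4,8,12-trimethyltrideca-3,7,11-trien-1-yl]-2H-chromen-6-yl}borate | CC(C)=CCC/C(C)=C/CC/C(C)=C/CC[C@@]1(C)C=Cc2cc([B-](OC)(OC)OC)cc(C)c2O1.[Li+] | intermediate (not isolated)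
17 | (2S)-2,8-dimethyl-2-[(3E,7E)-4,8,12-trimethyltrideca-3,7,11-trien-1-yl]-2H-chromen-6-ol | CC(C)=CCC/C(C)=C/CC/C(C)=C/CC[C@@]1(C)C=Cc2cc(O)cc(C)c2O1 | target

## Step count and risks

Total step count: 9. Longest linear sequence: 8 (steps 1, 2, 4, 5, 6, 7, 8, 9 from 1; step 3 makes sulfone 6 on the side).

Steps most likely to fail:

Step 6 (SNAr). A bulky tertiary alkoxide must attack a fluoride flanked by CHO and CH3, and the aldehyde can take up alkoxide. The fallback sets out from 9. Its alkoxide 11 is reacted with 5-bromo-2-fluoro-3-methylbenzonitrile (KH, DMF, 0 °C → rt), where the smaller, non-electrophilic cyano group activates the fluoride. This gives 5-bromo-3-methyl-2-{[(3S,6E,10E)-3,7,11,15-tetramethylhexadeca-1,6,10,14-tetraen-3-yl]oxy}benzonitrile F1. DIBAL-H (toluene, −78 °C) and buffered hydrolysis of the aldimine then give aldehyde 12, where the route is rejoined.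

Step 8 (ring-closing metathesis). A Ru-alkylidene formed at the tertiary-allylic vinyl group could close onto the nearest trisubstituted chain olefin (cyclopentene formation with loss of the chain, as linalool itself does), or the chelated benzylidene could stall. The fallback is a relay closure that sets out from 12. Wittig reaction with the ylide from (hex-5-en-1-yl)triphenylphosphonium bromide (KHMDS, THF, −78 °C → rt) gives 5-bromo-1-[(1Z)-hepta-1,6-dien-1-yl]-3-methyl-2-{[(3S,6E,10E)-3,7,11,15-tetramethylhexadeca-1,6,10,14-tetraen-3-yl]oxy}benzene F2. With Grubbs II the catalyst loads on the unhindered terminal olefin of the relay arm and expels cyclopentene, which places it on the benzylic carbon. From there only the six-membered closure onto the vinyl group is open, and the route is rejoined at 14.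

Step 9 (Ar–Br to Ar–OH). Butylation of 15 or over-oxidation of the electron-rich phenolate to the quinone may occur. The fallback sets out from 14 and goes directly to 17 by Pd-catalysed C–O coupling with hydroxide (tBuBrettPhos-Pd G3, KOH, dioxane/H2O, 60–80 °C, degassed, dark). No organolithium or boron species is involved and no new compound is made on the way (none F0).

Further compounds
F1 | step 6 | 5-bromo-3-methyl-2-{[(3S,6E,10E)-3,7,11,15-tetramethylhexadeca-1,6,10,14-tetraen-3-yl]oxy}benzonitrile | C=C[C@@](C)(Oc1c(C)cc(Br)cc1C#N)CC/C=C(\C)CC/C=C(\C)CCC=C(C)C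
F2 | step 8 | 5-bromo-1-[(1Z)-hepta-1,6-dien-1-yl]-3-methyl-2-{[(3S,6E,10E)-3,7,11,15-tetramethylhexadeca-1,6,10,14-tetraen-3-yl]oxy}benzene | C=C[C@@](C)(Oc1c(C)cc(Br)cc1/C=C\CCCC=C)CC/C=C(\C)CC/C=C(\C)CCC=C(C)C
F0 | step 9 | none | none
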